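Everything rests on closing ring B last, across C6–C7. Two features are exploited. C6 is attached to C5 next to C4, which carries both the C3 carbonyl and C19, so C4–C5–C6 can be written as a doubly acceptor-activated cyclopropane. C7–C8(=C17) is a 2-substituted allyl unit, the retron of an allylsilane. Under silyl Lewis acid catalysis the allylsilane opens the cyclopropane at C6. One operation closes ring B as a trans-decalin, fixes the C8(17) methylene and unmasks the C3/C19 β-keto ester for C4 methylation. The precursor is a bicyclo[4.1.0]heptanone (ring A only), built from methyl geranate, a 2-metallated allylsilane, a five-carbon keto ester and a one-carbon ylide.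

Key step: step 7

Remark: atom labels C1–C20 are the labdane positions of the target and are used for all intermediates.
Assumption: the amine catalyst of step 5 is taken to deliver the vinyl ketone to the enamine face that gives (S)-C10 in 14. Its pseudo-enantiomer (from quinidine) is used if the sense is the opposite.

Step 1
Reactants: 1 methyl geranate
Product: 2 methyl (2E)-3-methyl-6-oxohex-2-enoate
Conditions: O3 (1.0 equiv), CH2Cl2, −78 °C; then Me2S, −78 °C → rt
Reagents that add atoms: ozone, [O-][O+]=O
Why: Chemoselective ozonolysis, in which the electron-rich trisubstituted C6=C7 alkene should react much faster than the conjugated enoate, whose E geometry (later C13=C14) is carried unchanged to the target.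

Step 2
Reactants: 2 methyl (2E)-3-methyl-6-oxohex-2-enoate; 3 2-(triphenyl-λ5-phosphanylidene)propanal
Product: 4 methyl (2E,6E)-3,7-dimethyl-8-oxoocta-2,6-dienoate
Conditions: toluene, 90 °C
Reagents that add atoms: none
Why: Wittig olefination with a stabilised ylide, which should give the (E)-2-methyl enal and so places C5 (CHO), C10 with its methyl C20, and C9 as a Michael acceptor.

Step 3
Reactants: 4 methyl (2E,6E)-3,7-dimethyl-8-oxoocta-2,6-dienoate; 5 tert-butyl (2S)-2-amino-3,3-dimethylbutanoate (free base of the commercial hydrochloride)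
Product: 6 (E)-aldimine of 4 with 5
Conditions: 4 Å MS, CH2Cl2, 0 °C → rt
Reagents that add atoms: none
Why: Condensation of an aldehyde with a primary amine to the α,β-unsaturated aldimine, which installs a removable chelating auxiliary next to the acceptor.

Step 4
Reactants: 6 (E)-aldimine of 4 with 5; 7 (2-bromoprop-2-en-1-yl)trimethylsilane
Product: 10 methyl (2E,6R)-3,7-dimethyl-8-oxo-6-[3-(trimethylsilyl)prop-1-en-2-yl]oct-2-enoate (both C7 epimers), via Grignard reagent 8 (not isolated), via alkenylated aldimine 9 (not isolated)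
Conditions: 7, Mg, THF, rt; then 6, THF, −55 °C; aq. citric acid, pentane, 0 °C
Reagents that add atoms: water, O
Why: Chelation-controlled 1,4-addition of a Grignard reagent to a chiral α,β-unsaturated aldimine, in which Mg is held by the imine N and the ester C=O, the s-cis azadiene is attacked at C9 on the face away from the tert-butyl group (setting C9 as R), and mild acid hydrolysis frees the aldehyde; the C10 centre formed on protonation is immaterial because it is erased in step 5.

Step 5
Reactants: 10 methyl (2E,6R)-3,7-dimethyl-8-oxo-6-[3-(trimethylsilyl)prop-1-en-2-yl]oct-2-enoate; 11 methyl 5-methoxy-3-oxopentanoate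
Product: 14 methyl (3S)-3-{(3R,6E)-8-methoxy-6-methyl-8-oxo-2-[(trimethylsilyl)methyl]octa-1,6-dien-3-yl}-3-methyl-6-oxocyclohex-1-ene-1-carboxylate, via methyl 3-oxopent-4-enoate 12 (not isolated), via Michael adduct 13 (not isolated)
Conditions: 9-amino-9-deoxy-epi-quinine (20 mol %), 2-fluorobenzoic acid (40 mol %), 11 (slow addition), toluene, 40 °C; then piperidinium acetate (cat.), 4 Å MS, rt
Reagents that add atoms: none
Why: Robinson-type annulation, namely enamine-mediated Michael addition of the α-branched aldehyde to the vinyl ketone released from 11 by β-elimination of methanol, then intramolecular Knoevenagel condensation of C4 on C5; both C10 epimers of 10 converge on one trisubstituted enamine, one face of which is shielded by the chiral primary amine, and this sets quaternary C10.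

Step 6
Reactants: 14 enone ester
Product: 15 methyl (1S,5S,6R)-5-{(3R,6E)-8-methoxy-6-methyl-8-oxo-2-[(trimethylsilyl)methyl]octa-1,6-dien-3-yl}-5-methyl-2-oxobicyclo[4.1.0]heptane-1-carboxylate
Conditions: Me3S(O)I, NaH, DMSO–THF, 0 °C → rt
Reagents that add atoms: trimethylsulfoxonium iodide, C[S+](C)(C)=O.[I-]
Why: Corey–Chaykovsky cyclopropanation (Michael-initiated ring closure) of the doubly activated C4=C5 alkene, in which the ylide should attack C5 anti to the branched C9 substituent on C10 (syn to the C10 methyl), setting C5, after which the necessarily cis closure fixes C4; the β,β-disubstituted side-chain enoate is far less electrophilic.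

Step 7
Reactants: 15 cyclopropyl keto ester
Product: 17 dimethyl 3-oxo-18-norlabda-8(17),13E-diene-15,19-dioate (5α-H, 9α-H, 10β-CH3; C4 epimers and enol equilibrate, drawn with the equatorial ester), via silyl enol ether 16 (not isolated)
Conditions: TMSNTf2 (10–20 mol %), 2,6-di-tert-butyl-4-methylpyridine, CH2Cl2, −78 → −20 °C; aq. NH4Cl work-up
Reagents that add atoms: none
Why: The silyl Lewis acid silylates the C3 carbonyl oxygen of 15 and polarises the external C4–C6 bond of the doubly activated cyclopropane; C7 of the allylsilane attacks the unhindered methylene C6 from the side opposite C4, the β-silyl cation at C8 loses Me3Si+ (which carries the chain), and silyl enol ether 16 is hydrolysed to 17 on work-up. The closest known reaction types are the acid-promoted cyclisation of olefinic acylcyclopropanes (homoconjugate 1,5-addition) and the allylsilane-terminated cation–olefin cyclisation. Ring B closes through a chair-like 6-exo-tet mode at C6 (6-endo with respect to C7=C8), the carbocyclic counterpart of the opening of an epoxide at its distal carbon in epoxy-olefin cyclisations. No bond to C5, C9 or C10 is broken, so the β-oriented C5–C6 bond set in step 6 becomes an equatorial ring bond of a trans-decalin with 5α-H and an equatorial C9 side chain, while C4 is planarised and is set again in step 8. The step needs attack at C6 and not at C5, secured by the contrast between a CH2 and a CH flanked by quaternary C10 and by ring size (six against five), and it needs an exocyclic alkene only, secured by loss of silicon from C17. The hindered pyridine scavenges protons so that protodesilylation should not compete, and the side-chain enoate is a spectator.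

Step 8
Reactants: 17 decalin β-keto ester
Product: 18 dimethyl 3-oxolabda-8(17),13E-diene-15,19-dioate (4α-CH3, 4β-CO2CH3)
Conditions: MeI, K2CO3, acetone, rt
Reagents that add atoms: iodomethane, CI
Why: C-alkylation of a β-keto ester enolate, in which MeI should approach C4 from the α face (equatorial entry), away from the 1,3-diaxial C10 methyl, so that C18 becomes 4α and the ester C19 becomes 4β (axial).

Step 9
Reactants: 18 dimethyl 3-oxolabda-8(17),13E-diene-15,19-dioate
Product: 19 dimethyl 3β-hydroxylabda-8(17),13E-diene-15,19-dioate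
Conditions: NaBH4, MeOH, −20 → 0 °C
Reagents that add atoms: none
Why: Borohydride reduction of the ketone by axial attack from the α face, the β face being screened by the axial 4β-ester and the 10β-methyl, which should give the equatorial 3β-alcohol and leave both esters and both alkenes untouched.

Step 10
Reactants: 19 dimethyl 3β-hydroxylabda-8(17),13E-diene-15,19-dioate
Product: 20 3β-hydroxylabda-8(17),13E-diene-15,19-dioic acid (3β-hydroxyagathic acid)
Conditions: n-PrSH, n-BuLi, HMPA, rt; then 1 M HCl
Reagents that add atoms: none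
Why: SN2 dealkylation of both methyl esters by thiolate at the O-methyl carbon, the method of choice for a hindered axial ester that resists acyl–oxygen hydrolysis, under conditions too weakly basic for retro-aldol cleavage of the β-hydroxy ester.

Step 11
Reactants: 20 3β-hydroxyagathic acid
Product: 21 3β-acetoxy-agathic acid
Conditions: Ac2O, pyridine, DMAP (cat.), rt; then H2O–THF, rt
Reagents that add atoms: acetic anhydride, CC(=O)OC(C)=O
Why: DMAP-catalysed O-acetylation of the equatorial secondary alcohol with retention at C3, any mixed anhydride formed at C15 or C19 being hydrolysed in the aqueous stir.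

Compound list
1 | methyl geranate, methyl (2E)-3,7-dimethylocta-2,6-dienoate | COC(=O)/C=C(\C)CCC=C(C)C | starting material
2 | methyl (2E)-3-methyl-6-oxohex-2-enoate | COC(=O)/C=C(\C)CCC=O | intermediate
3 | 2-(triphenyl-λ5-phosphanylidene)propanal | CC(C=O)=P(c1ccccc1)(c1ccccc1)c1ccccc1 | starting material
4 | methyl (2E,6E)-3,7-dimethyl-8-oxoocta-2,6-dienoate | COC(=O)/C=C(\C)CC/C=C(\C)C=O | intermediate
5 | tert-butyl (2S)-2-amino-3,3-dimethylbutanoate | N[C@@H](C(C)(C)C)C(=O)OC(C)(C)C | starting material
6 | (E)-aldimine of 4 with 5 | COC(=O)/C=C(\C)CC/C=C(\C)/C=N/[C@@H](C(C)(C)C)C(=O)OC(C)(C)C | intermediate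
7 | (2-bromoprop-2-en-1-yl)trimethylsilane | C[Si](C)(C)CC(Br)=C | starting material
8 | [3-(trimethylsilyl)prop-1-en-2-yl]magnesium bromide | C[Si](C)(C)CC(=C)[Mg]Br | intermediate
9 | alkenylated aldimine (C9 R, C10 epimers) | C[Si](C)(C)CC(=C)[C@H](CC/C(C)=C/C(=O)OC)C(C)/C=N/[C@@H](C(C)(C)C)C(=O)OC(C)(C)C | intermediate
10 | methyl (2E,6R)-3,7-dimethyl-8-oxo-6-[3-(trimethylsilyl)prop-1-en-2-yl]oct-2-enoate (C7 epimers) | C[Si](C)(C)CC(=C)[C@H](CC/C(C)=C/C(=O)OC)C(C)C=O | intermediate
11 | methyl 5-methoxy-3-oxopentanoate | COCCC(=O)CC(=O)OC | starting material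
12 | methyl 3-oxopent-4-enoate | C=CC(=O)CC(=O)OC | intermediate
13 | dimethyl (2E,6R,7R)-7-formyl-3,7-dimethyl-10-oxo-6-[3-(trimethylsilyl)prop-1-en-2-yl]dodec-2-enedioate | C[Si](C)(C)CC(=C)[C@H](CC/C(C)=C/C(=O)OC)[C@](C)(C=O)CCC(=O)CC(=O)OC | intermediate
14 | methyl (3S)-3-{(3R,6E)-8-methoxy-6-methyl-8-oxo-2-[(trimethylsilyl)methyl]octa-1,6-dien-3-yl}-3-methyl-6-oxocyclohex-1-ene-1-carboxylate | C[Si](C)(C)CC(=C)[C@H](CC/C(C)=C/C(=O)OC)[C@@]1(C)CCC(=O)C(C(=O)OC)=C1 | intermediate
15 | methyl (1S,5S,6R)-5-{(3R,6E)-8-methoxy-6-methyl-8-oxo-2-[(trimethylsilyl)methyl]octa-1,6-dien-3-yl}-5-methyl-2-oxobicyclo[4.1.0]heptane-1-carboxylate | C[Si](C)(C)CC(=C)[C@H](CC/C(C)=C/C(=O)OC)[C@@]1(C)CCC(=O)[C@]2(C(=O)OC)C[C@H]12 | intermediate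
16 | dimethyl 3-(trimethylsilyloxy)-18-norlabda-3,8(17),13E-triene-15,19-dioate | C=C1CC[C@@H]2[C@](C)(CCC(O[Si](C)(C)C)=C2C(=O)OC)[C@H]1CC/C(C)=C/C(=O)OC | intermediate
17 | dimethyl 3-oxo-18-norlabda-8(17),13E-diene-15,19-dioate | C=C1CC[C@@H]2[C@](C)(CCC(=O)[C@H]2C(=O)OC)[C@H]1CC/C(C)=C/C(=O)OC | intermediate
18 | dimethyl 3-oxolabda-8(17),13E-diene-15,19-dioate | C=C1CC[C@@H]2[C@](C)(CCC(=O)[C@]2(C)C(=O)OC)[C@H]1CC/C(C)=C/C(=O)OC | intermediate
19 | dimethyl 3β-hydroxylabda-8(17),13E-diene-15,19-dioate | C=C1CC[C@@H]2[C@](C)(CC[C@H](O)[C@]2(C)C(=O)OC)[C@H]1CC/C(C)=C/C(=O)OC | intermediate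
20 | 3β-hydroxylabda-8(17),13E-diene-15,19-dioic acid | C=C1CC[C@@H]2[C@](C)(CC[C@H](O)[C@]2(C)C(=O)O)[C@H]1CC/C(C)=C/C(=O)O | intermediate
21 | 3β-acetoxy-agathic acid | C=C1CC[C@@H]2[C@](C)(CC[C@H](OC(C)=O)[C@]2(C)C(=O)O)[C@H]1CC/C(C)=C/C(=O)O | target

Total step count: 11. Longest linear sequence: 11 (steps 1–11).

Steps most likely to fail

Step 7. The backside approach of C7 to C6 is geometrically demanding. Protodesilylation of the allylsilane, or opening of the cyclopropane by an oxygen or external nucleophile, may therefore outrun ring closure.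

The fallback brings C6 in as an aldehyde carbon and closes the same bond by an intramolecular Hosomi–Sakurai reaction. It sets out from 14 and returns at 18.
- 2-Lithio-1,3-dithiane is added 1,4 to 14 (THF–DMPU, −78 °C), anti to the C9 substituent. The enolate is quenched with MeI anti to the new C5 substituent, giving the dithianyl keto ester F1.
- MeI/CaCO3 in aqueous MeCN frees the C6 aldehyde F2.
- BF3·OEt2 (CH2Cl2, −78 °C) closes ring B to the 6-hydroxy decalin F3.
- 1,1'-Thiocarbonyldiimidazole (DMAP, ClCH2CH2Cl, reflux) gives the imidazolylthiocarbonate F4.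
- Bu3SnH/AIBN (toluene, 90 °C, Barton–McCombie deoxygenation) delivers 18.

Step 5. The likely problems are poor facial selectivity at the quaternary C10, because the catalyst must override the bias of the neighbouring C9 centre, and self-condensation of the liberated vinyl ketone.

Step 4. The likely problems are competing 1,2-addition to the C=N bond, attack of the Grignard reagent on the methyl ester, and loss of facial control if the α-methyl group twists the azadiene out of the s-cis chelate.

The fallback moves the auxiliary to the acid oxidation level and uses an α-unsubstituted acceptor. It sets out from 2 and returns at 10.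
- Horner–Wadsworth–Emmons reaction of 2 with diethyl {2-oxo-2-[(4S)-2-oxo-4-phenyl-1,3-oxazolidin-3-yl]ethyl}phosphonate (LiCl, iPr2NEt, MeCN) gives the enoyl imide F5.
- Copper-mediated conjugate addition of 8 (CuBr·SMe2, THF, −40 °C), anti to the phenyl group, gives the adduct F6 with C9 (R).
- NaHMDS/MeI (−78 °C) gives the α-methyl imide F7.
- LiBH4/H2O (Et2O, 0 °C) gives the alcohol F8.
- DMP oxidation gives 10 as one C7 epimer.

Further compounds
F1 | step 7 | dithianyl keto ester (ring A of 18 with C6 as 1,3-dithian-2-yl, allylsilane arm intact) | C[Si](C)(C)CC(=C)[C@H](CC/C(C)=C/C(=O)OC)[C@@]1(C)CCC(=O)[C@](C)(C(=O)OC)[C@@H]1C2SCCCS2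
F2 | step 7 | C6 aldehyde | C[Si](C)(C)CC(=C)[C@H](CC/C(C)=C/C(=O)OC)[C@@]1(C)CCC(=O)[C@](C)(C(=O)OC)[C@@H]1C=O
F3 | step 7 | dimethyl 6-hydroxy-3-oxolabda-8(17),13E-diene-15,19-dioate (C6 epimers) | C=C1CC(O)[C@@H]2[C@](C)(CCC(=O)[C@]2(C)C(=O)OC)[C@H]1CC/C(C)=C/C(=O)OC
F4 | step 7 | 6-O-(imidazol-1-ylthiocarbonyl) derivative of F3 | C=C1CC(OC(=S)n3ccnc3)[C@@H]2[C@](C)(CCC(=O)[C@]2(C)C(=O)OC)[C@H]1CC/C(C)=C/C(=O)OC
F5 | step 4 | enoyl imide | COC(=O)/C=C(\C)CC/C=C/C(=O)N1[C@@H](c2ccccc2)COC1=O
F6 | step 4 | conjugate adduct | C[Si](C)(C)CC(=C)[C@H](CC/C(C)=C/C(=O)OC)CC(=O)N1[C@@H](c2ccccc2)COC1=O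
F7 | step 4 | α-methyl imide | C[Si](C)(C)CC(=C)[C@H](CC/C(C)=C/C(=O)OC)[C@H](C)C(=O)N1[C@@H](c2ccccc2)COC1=O
F8 | step 4 | primary alcohol | C[Si](C)(C)CC(=C)[C@H](CC/C(C)=C/C(=O)OC)[C@H](C)CO
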